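**Plan**

- Retrosynthesis (drimane numbering): the C11–O ester bond is cut first, giving (−)-drimenol and caffeic acid. Next the C9–C11 bond is cut back to an 11-nor-9-ketone, then C3–C4 of ring A, then the C10–C1 and C10–CH3 bonds, which leaves (R)-carvone.
- Enabling feature: ring B (C5–C10) with the C7=C8(C12) alkene, C9 as carbonyl carbon, C10 as its α′-carbon and the C5 stereocentre is a carvone ring. The carvone isopropenyl carbon is the gem-dimethyl carbon C4, so a tertiary C4 radical can be joined to C3 of a C1–C2=C3 acceptor arm placed on C10.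
- Forward order: ring B is bought; C10 is made quaternary by methylation and sulfonylallylation; ring A closes by radical C3–C4 bond formation; C11 is added at C9; the sulfone is removed; the caffeate is attached last.
- Stereochemistry: C5 comes from (R)-carvone; C10 from enolate alkylation anti to the isopropenyl group; C9 from α-face hydroboration opposite the axial C10 methyl; the (E)-alkene from caffeic acid.

Key step: step 5

Remark: monocycles carry carvone numbering (C1 carbonyl, C5 isopropenyl-bearing, C6 α′) and bicycles drimane numbering; the sulfone-bearing C2 of 9–12 is drawn as the equatorial 2α epimer, and its epimer would serve equally because step 8 erases this centre.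

**Route**

Step 1
Reactants: 1 (R)-(−)-carvone
Product: 3 trans-6-methylcarvone, via lithium dienolate 2 (not isolated)
Conditions: LiN(iPr)2, THF, −78 °C; MeI, −78 → 0 °C
Reagents that add atoms: iodomethane, CI
Why: Kinetic deprotonation of the cross-conjugated enone at the α′-carbon C6 and SN2 methylation of the lithium enolate (enolate alkylation); the methyl group should enter mainly anti to the C5 isopropenyl group, and the minor C6 epimer is carried along because C6 is planarised again in step 4.

Step 2
Reactants: 4 phenyl vinyl sulfone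
Product: 5 2-(phenylsulfonyl)prop-2-en-1-ol
Conditions: 37% aq. HCHO, DABCO, THF, rt
Reagents that add atoms: formaldehyde, C=O
Why: Morita–Baylis–Hillman reaction, in which DABCO adds reversibly to the vinyl sulfone, the α-sulfonyl carbanion is hydroxymethylated by formaldehyde and the amine is expelled, placing CH2OH on the sulfonyl-bearing carbon without forming a stereocentre.

Step 3
Reactants: 5 2-(phenylsulfonyl)prop-2-en-1-ol
Product: 6 3-bromo-2-(phenylsulfonyl)prop-1-ene
Conditions: PBr3, Et2O, 0 °C → rt
Reagents that add atoms: phosphorus tribromide, BrP(Br)Br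
Why: Conversion of a primary allylic alcohol into the bromide by bromide displacement of its phosphite ester; direct and allylic displacement lead to the same constitution, so no regiochemical question arises.

Step 4
Reactants: 3 trans-6-methylcarvone; 6 3-bromo-2-(phenylsulfonyl)prop-1-ene
Product: 8 (5S,6S)-2,6-dimethyl-6-[2-(phenylsulfonyl)prop-2-en-1-yl]-5-(prop-1-en-2-yl)cyclohex-2-en-1-one, via lithium enolate 7 (not isolated)
Conditions: LiN(iPr)2, THF, −78 °C; then 6 (1.3 equiv), −78 → −40 °C
Reagents that add atoms: none
Why: Enolate alkylation in which LiN(iPr)2 removes the only α′-hydrogen of both C6 epimers of 3 to give one tetrasubstituted enolate, which attacks the doubly activated allylic bromide (SN2 or conjugate addition–elimination, both giving the same product) on the face anti to the neighbouring C5 isopropenyl group, so the sulfonylallyl arm ends trans and the methyl cis to the isopropenyl group and the quaternary centre (future C10, S) is set under substrate control.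

Step 5
Reactants: 8 (5S,6S)-2,6-dimethyl-6-[2-(phenylsulfonyl)prop-2-en-1-yl]-5-(prop-1-en-2-yl)cyclohex-2-en-1-one
Product: 9 (2S,5S,10S)-2-(phenylsulfonyl)-11-nordrim-7-en-9-one
Conditions: Fe(acac)3 (0.3 equiv), PhSiH3 (2.5 equiv), EtOH/ethylene glycol 5:1, 0.02 M, 60 °C
Reagents that add atoms: none
Why: Fe(acac)3 and PhSiH3 in ethanol generate a trivalent iron hydride that transfers a hydrogen atom to the CH2 terminus of the electron-rich isopropenyl group, which leaves the tertiary C4 radical and divalent iron; the radical adds to the unsubstituted β-carbon C3 of the vinyl sulfone arm, and the α-sulfonyl radical at C2 is reduced by divalent iron to the carbanion and protonated by the alcohol, which returns trivalent iron. The closest known reaction type is the iron-hydride reductive olefin coupling (hydrogen-atom-transfer Giese addition) of unactivated 1,1-disubstituted alkenes with vinyl sulfones and other acceptor alkenes, used here in its intramolecular form. Ring A (C1–C5 and C10) closes 6-endo-trig through the new C3–C4 bond, because the 5-exo alternative would require attack at the fully substituted, sulfonyl-bearing C2, which is hindered and polarity-mismatched for a nucleophilic tertiary radical. The ring-fusion centres C5 and C10 are present before the step and carry the two reacting arms trans and diequatorial on ring B, so a chair-like closure gives the trans-decalin directly; the only new stereocentre, C2, is set in the final protonation, should prefer the equatorial 2α-sulfone and is of no consequence since step 8 removes it. The selectivity required is hydrogen-atom transfer to the isopropenyl group only, and it is secured because the enone and the vinyl sulfone are electron-poor alkenes that act as radical acceptors and not as hydrogen-atom acceptors toward iron hydrides, while the enone offers the C4 radical only four-membered or bridged modes of attack.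

Step 6
Reactants: 9 (2S,5S,10S)-2-(phenylsulfonyl)-11-nordrim-7-en-9-one
Product: 10 (2S,5S,10S)-2-(phenylsulfonyl)drima-7,9(11)-diene
Conditions: Cp2TiMe2 (3 equiv), toluene/THF, 75 °C, dark
Reagents that add atoms: dimethyltitanocene, C[Ti](C)(C1C=CC=C1)C1C=CC=C1
Why: Petasis methylenation, in which thermolysis of Cp2TiMe2 gives Cp2Ti=CH2 that olefinates the hindered, non-enolisable C9 ketone through an oxatitanacyclobutane under non-basic conditions that leave the sulfone and the C7=C8 alkene untouched; no stereocentre is involved.

Step 7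
Reactants: 10 (2S,5S,10S)-2-(phenylsulfonyl)drima-7,9(11)-diene
Product: 12 (2S,5S,9S,10S)-2-(phenylsulfonyl)drim-7-en-11-ol, via B-alkyl-9-BBN adduct 11 (not isolated)
Conditions: 9-BBN, THF, 0 → 60 °C; then NaOH, 30% H2O2, 0 °C → rt
Reagents that add atoms: hydrogen peroxide, OO
Why: Hydroboration–oxidation in which 9-BBN adds to the unhindered terminal carbon C11 of the exocyclic 1,1-disubstituted alkene in preference to the trisubstituted ring alkene, with syn delivery of hydrogen to C9 on the α face opposite the axial C10 methyl group (9α-H, equatorial C11 arm, C9 = S), and alkaline H2O2 oxidises the C–B bond with retention.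

Step 8
Reactants: 12 (2S,5S,9S,10S)-2-(phenylsulfonyl)drim-7-en-11-ol
Product: 13 (−)-drimenol
Conditions: 6% Na(Hg), Na2HPO4, MeOH/THF, −20 → 0 °C
Reagents that add atoms: none
Why: Reductive desulfonylation of an unactivated alkyl phenyl sulfone by electron transfer from sodium amalgam in buffered methanol (C–S fragmentation of the radical anion, then reduction and protonation at C2) removes the only extra stereocentre, while the isolated trisubstituted alkene, the primary alcohol and C5, C9 and C10 are untouched.

Step 9
Reactants: 14 caffeic acid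
Product: 16 (E)-3,4-bis(tert-butyldimethylsilyloxy)cinnamic acid, via silyl ester 15 (not isolated)
Conditions: TBSCl (3.5 equiv), imidazole, DMF, rt; then AcOH/THF/H2O 3:1:1, rt
Reagents that add atoms: tert-butyldimethylsilyl chloride, CC(C)(C)[Si](C)(C)Cl
Why: Silylation of both phenols and the acid with TBSCl and imidazole, then selective hydrolysis of the labile silyl ester in aqueous acetic acid, which aryl silyl ethers survive; the (E)-alkene is carried through unchanged.

Step 10
Reactants: 13 (−)-drimenol; 16 (E)-3,4-bis(tert-butyldimethylsilyloxy)cinnamic acid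
Product: 17 drimenyl (E)-3,4-bis(tert-butyldimethylsilyloxy)cinnamate
Conditions: DCC, DMAP (0.2 equiv), CH2Cl2, 0 °C → rt
Reagents that add atoms: none
Why: Steglich esterification (carbodiimide activation with DMAP as acyl-transfer catalyst) of the primary C11 alcohol; the silyl ethers prevent phenol acylation and neither a stereocentre nor the alkene geometry is affected.

Step 11
Reactants: 17 drimenyl (E)-3,4-bis(tert-butyldimethylsilyloxy)cinnamate
Product: 18 drimenyl caffeate (CNP0265201.1)
Conditions: Bu4NF (2.2 equiv), AcOH (2.5 equiv), THF, 0 °C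
Reagents that add atoms: none
Why: Fluoride-mediated cleavage of the two aryl silyl ethers, buffered with acetic acid so that the phenoxides are protonated at once and the cinnamate ester, the catechol and the ring alkene are not exposed to base.

**Compound list**

1 | (R)-(−)-carvone, (5R)-2-methyl-5-(prop-1-en-2-yl)cyclohex-2-en-1-one | CC1=CC[C@@H](C(C)=C)CC1=O | starting material
2 | kinetic lithium dienolate of carvone (O–Li on C1, C1=C6 and C2=C3 double bonds, 5R) | CC1=CC[C@@H](C(C)=C)C=C1O[Li] | intermediate
3 | trans-6-methylcarvone, (5R,6S)-2,6-dimethyl-5-(prop-1-en-2-yl)cyclohex-2-en-1-one (minor 6-epimer carried along) | CC1=CC[C@@H](C(C)=C)[C@H](C)C1=O | intermediate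
4 | phenyl vinyl sulfone | C=CS(=O)(=O)c1ccccc1 | starting material
5 | 2-(phenylsulfonyl)prop-2-en-1-ol | OCC(=C)S(=O)(=O)c1ccccc1 | intermediate
6 | 3-bromo-2-(phenylsulfonyl)prop-1-ene | BrCC(=C)S(=O)(=O)c1ccccc1 | intermediate
7 | lithium enolate of 3 (O–Li on C1, C1=C6 tetrasubstituted, 5S) | CC1=CC[C@@H](C(C)=C)C(C)=C1O[Li] | intermediate
8 | (5S,6S)-2,6-dimethyl-6-[2-(phenylsulfonyl)prop-2-en-1-yl]-5-(prop-1-en-2-yl)cyclohex-2-en-1-one (sulfonylallyl trans to isopropenyl) | CC1=CC[C@@H](C(C)=C)[C@](C)(CC(=C)S(=O)(=O)c2ccccc2)C1=O | intermediate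
9 | (2S,5S,10S)-2-(phenylsulfonyl)-11-nordrim-7-en-9-one, i.e. (4aS,7S,8aS)-2,5,5,8a-tetramethyl-7-(phenylsulfonyl)-4a,5,6,7,8,8a-hexahydronaphthalen-1(4H)-one (trans-decalin, 10β-CH3, 5α-H, 2α-sulfone) | CC1=CC[C@H]2C(C)(C)C[C@H](S(=O)(=O)c3ccccc3)C[C@]2(C)C1=O | intermediate
10 | (2S,5S,10S)-2-(phenylsulfonyl)drima-7,9(11)-diene (9-methylene compound) | CC1=CC[C@H]2C(C)(C)C[C@H](S(=O)(=O)c3ccccc3)C[C@]2(C)C1=C | intermediate
11 | B-[(2S,5S,9S,10R)-2-(phenylsulfonyl)drim-7-en-11-yl]-9-borabicyclo[3.3.1]nonane | CC1=CC[C@H]2C(C)(C)C[C@H](S(=O)(=O)c3ccccc3)C[C@]2(C)[C@H]1CB1C2CCCC1CCC2 | intermediate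
12 | (2S,5S,9S,10S)-2-(phenylsulfonyl)drim-7-en-11-ol (9α-H, 11-CH2OH β) | CC1=CC[C@H]2C(C)(C)C[C@H](S(=O)(=O)c3ccccc3)C[C@]2(C)[C@H]1CO | intermediate
13 | (−)-drimenol, (5S,9S,10S)-drim-7-en-11-ol, [(1S,4aS,8aS)-2,5,5,8a-tetramethyl-1,4,4a,5,6,7,8,8a-octahydronaphthalen-1-yl]methanol | CC1=CC[C@H]2C(C)(C)CCC[C@]2(C)[C@H]1CO | intermediate
14 | caffeic acid, (E)-3-(3,4-dihydroxyphenyl)prop-2-enoic acid | OC(=O)/C=C/c1ccc(O)c(O)c1 | starting material
15 | tert-butyldimethylsilyl (E)-3,4-bis(tert-butyldimethylsilyloxy)cinnamate | CC(C)(C)[Si](C)(C)OC(=O)/C=C/c1ccc(O[Si](C)(C)C(C)(C)C)c(O[Si](C)(C)C(C)(C)C)c1 | intermediate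
16 | (E)-3,4-bis(tert-butyldimethylsilyloxy)cinnamic acid | OC(=O)/C=C/c1ccc(O[Si](C)(C)C(C)(C)C)c(O[Si](C)(C)C(C)(C)C)c1 | intermediate
17 | (5S,9S,10S)-drim-7-en-11-yl (E)-3,4-bis(tert-butyldimethylsilyloxy)cinnamate | CC1=CC[C@H]2C(C)(C)CCC[C@]2(C)[C@H]1COC(=O)/C=C/c1ccc(O[Si](C)(C)C(C)(C)C)c(O[Si](C)(C)C(C)(C)C)c1 | intermediate
18 | (5S,9S,10S)-drim-7-en-11-yl (E)-3-(3,4-dihydroxyphenyl)prop-2-enoate, drimenyl caffeate (CNP0265201.1) | CC1=CC[C@H]2C(C)(C)CCC[C@]2(C)[C@H]1COC(=O)/C=C/c1ccc(O)c(O)c1 | target

**Step count and risks**

Total step count: 11. Longest linear sequence: 9 steps from phenyl vinyl sulfone (steps 2, 3, 4, 5, 6, 7, 8, 10, 11); 8 steps from (R)-carvone (steps 1, 4, 5, 6, 7, 8, 10, 11).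

Steps most likely to fail:

Step 5. The tertiary C4 radical may take a second hydrogen atom before it reaches the acceptor, which amounts to hydrogenation of the isopropenyl group. The iron hydride may also engage the enone. The fallback generates the same radical by halogen abstraction. It sets out from 8: Markovnikov hydrobromination of the isopropenyl group (HBr in AcOH, 0 °C, the classical carvone hydrobromide reaction; the electron-poor enone and vinyl sulfone are not protonated) should give the tertiary bromide (5R,6S)-5-(2-bromopropan-2-yl)-2,6-dimethyl-6-[2-(phenylsulfonyl)prop-2-en-1-yl]cyclohex-2-en-1-one F1. Slow addition of Bu3SnH with AIBN in benzene at 80 °C keeps the hydride concentration low, so the C4 radical should close 6-endo onto C3 before it is reduced. The sequence comes back to the route at 9.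

Step 4. The product is itself a vinyl sulfone and may capture a second enolate. The liberated amine may consume the bromide, and the very reactive electrophile may erode the facial selectivity at the quaternary centre. The fallback installs the arm as a plain allylic halide and introduces sulfur afterwards. It sets out from 3: enolate 7 is alkylated with 2,3-dibromopropene (THF, −78 → 0 °C) anti to the isopropenyl group to give (5S,6S)-6-(2-bromoprop-2-en-1-yl)-2,6-dimethyl-5-(prop-1-en-2-yl)cyclohex-2-en-1-one F2. The vinyl bromide is then coupled with PhSO2Na under copper catalysis (CuI, sodium L-prolinate, DMSO, 95 °C). The sequence comes back to the route at 8.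

Step 7. Facial selectivity of the borane at the exocyclic C9=C11 bond may be poor, giving a mixture of C9 epimers. The fallback moves the stereo-determining event to a kinetic protonation through which both epimers converge. It sets out from 10:
- The hydroboration–oxidation is run as before, and 12 is taken on unseparated from its C9 epimer (2S,5S,9R,10S)-2-(phenylsulfonyl)drim-7-en-11-ol F3.
- Dess–Martin periodinane with NaHCO3 in CH2Cl2 gives the aldehydes (2S,5S,9R,10S)-2-(phenylsulfonyl)drim-7-en-11-al F4 and (2S,5S,9S,10S)-2-(phenylsulfonyl)drim-7-en-11-al F5.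
- KN(SiMe3)2 in THF at −78 °C removes the C9 hydrogen, which is allylic and α to the formyl group, from both aldehydes and should give the single potassium dienolate of 2-(phenylsulfonyl)drim-7-en-11-al F6.
- Quenching with AcOH at −78 °C should protonate the α-carbon C9 axially on the α face opposite the C10 methyl, giving F5 as the β,γ-unsaturated aldehyde.
- NaBH4 in MeOH at 0 °C reduces F5, and the sequence comes back to the route at 12.

**Further compounds**

F1 | step 5 | (5R,6S)-5-(2-bromopropan-2-yl)-2,6-dimethyl-6-[2-(phenylsulfonyl)prop-2-en-1-yl]cyclohex-2-en-1-one | CC1=CC[C@@H](C(C)(C)Br)[C@](C)(CC(=C)S(=O)(=O)c2ccccc2)C1=O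
F2 | step 4 | (5S,6S)-6-(2-bromoprop-2-en-1-yl)-2,6-dimethyl-5-(prop-1-en-2-yl)cyclohex-2-en-1-one | CC1=CC[C@@H](C(C)=C)[C@](C)(CC(Br)=C)C1=O
F3 | step 7 | (2S,5S,9R,10S)-2-(phenylsulfonyl)drim-7-en-11-ol (9-epimer of 12) | CC1=CC[C@H]2C(C)(C)C[C@H](S(=O)(=O)c3ccccc3)C[C@]2(C)[C@@H]1CO
F4 | step 7 | (2S,5S,9R,10S)-2-(phenylsulfonyl)drim-7-en-11-al | CC1=CC[C@H]2C(C)(C)C[C@H](S(=O)(=O)c3ccccc3)C[C@]2(C)[C@@H]1C=O
F5 | step 7 | (2S,5S,9S,10S)-2-(phenylsulfonyl)drim-7-en-11-al | CC1=CC[C@H]2C(C)(C)C[C@H](S(=O)(=O)c3ccccc3)C[C@]2(C)[C@H]1C=O
F6 | step 7 | potassium dienolate of 2-(phenylsulfonyl)drim-7-en-11-al (C9=C11–O–K, C7=C8) | CC1=CC[C@H]2C(C)(C)C[C@H](S(=O)(=O)c3ccccc3)C[C@]2(C)C1=CO[K]
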